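**Plan**
- Retrosynthesis: once the benzyl and silyl groups are removed, the upper C3–OH and C2–H go back to the C2=C3 bond of a 2,4-diaryl-4H-chromene, which is cut by enol ether–alkene ring-closing metathesis. The enol ether goes back to an aryl benzoate (O1–C2), the upper C4–C4a bond to an aromatic Claisen rearrangement of an aryl cinnamyl ether made by a Mitsunobu reaction, and the three-carbon chain to C8 of a protected epicatechin-4β-ol.
- Enabling feature: in upper ring C the C2–C3 bond joins two oxygen-bearing carbons. C2 with ring B and O1 is, one oxidation level down, the carbonyl carbon of a benzoate on the ring A oxygen, and C3 is the inner carbon of a vinyl group on C4. A methylenated ester and that vinyl group, held ortho on ring A, can therefore close ring C.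
- Forward order: rings D, E and F are kept from (−)-epicatechin and receive the C4 oxygen first. Ring A is attached through upper C4 (Mitsunobu, Claisen), ring B by esterification, and ring C closes last by metathesis and is then oxygenated at C3.
- Stereochemistry: lower C2 and C3 come from (−)-epicatechin, and lower C4 from water adding anti to the 3-OH in the DDQ oxidation. Upper C4 forms unselectively in the Claisen step, and the correct series is isolated as a diastereomer after hydroboration. Hydroboration sets upper C2 by syn addition anti to the C4 aryl group, and upper C3 is set by oxidation and hydride delivery anti to both aryl groups.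

Key step: step 12

**Remarks on the chemistry**
- Flavan numbering is used. "Upper" is the new unit (rings A, B, C) and "lower" the epicatechin-derived unit (rings D, E, F). Bn = benzyl, TBS = tert-butyldimethylsilyl. Ar(L) is the C8-linked lower unit of 4: (2R,3S,4S)-5,7-bis(benzyloxy)-2-[3,4-bis(benzyloxy)phenyl]-3,4-bis(TBS-oxy)chroman-8-yl, 2,3-cis-3,4-trans. Its C3 label is S only because silicon outranks carbon.
- Assumption: 11 and 15 are purchased. The two alcohols formed in step 13 have mirror-image upper units on the same lower unit and are therefore diastereomers; they are assumed to separate on silica gel. The one derived from the (4S) epimer of 18, with upper unit (2R,3S,4S), is discarded and carries no number because nothing is made from it.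
- The cis-2,4-diaryl ketone 21 is nearly symmetric about its carbonyl group, so the absolute sense of the upper unit is fixed by the separation in step 13 and not by a chiral reductant.
- The lower C4 hydroxyl is introduced on the monomer. A benzylic oxidation after ring C exists could not tell lower C4–H from the doubly benzylic upper C4–H.

**Route**

Step 1
Reactants: 1 (−)-epicatechin
Product: 2 tetra-O-benzylepicatechin (benzyl on O5, O7, O3' and O4')
Conditions: BnBr, K2CO3, DMF, 0 °C to rt
Reagents that add atoms: benzyl bromide BrCc1ccccc1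
Why: Williamson etherification in which K2CO3 deprotonates only the four phenols, so the 3-OH stays free and C2 and C3 are untouched.

Step 2
Reactants: 2 tetra-O-benzylepicatechin
Product: 3 tetra-O-benzylepicatechin-4β-ol, the (2R,3R,4S)-3,4-diol
Conditions: DDQ, CH2Cl2/H2O, rt
Reagents that add atoms: water O
Why: DDQ benzylic oxidation, in which hydride abstraction from C4 gives a cation stabilised by the 5,7-dioxygenated ring D and water adds anti to the axial 3-OH, setting lower C4 as 4β (3,4-trans, 4S).

Step 3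
Reactants: 3 the 3,4-diol
Product: 4 bis-O-TBS ether of 3 (O3 and O4 silylated)
Conditions: TBSOTf, 2,6-lutidine, CH2Cl2, −40 to 0 °C
Reagents that add atoms: tert-butyldimethylsilyl trifluoromethanesulfonate CC(C)(C)[Si](C)(C)OS(=O)(=O)C(F)(F)F
Why: Silylation of both secondary alcohols by a silyl triflate, with excess lutidine keeping the medium acid-free so that the benzylic C4–O bond does not ionise.

Step 4
Reactants: 4 bis-TBS ether
Product: 5 Ar(L)–Br (C8 bromide of 4)
Conditions: NBS, CH2Cl2, −78 °C to rt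
Reagents that add atoms: N-bromosuccinimide O=C1CCC(=O)N1Br
Why: Electrophilic aromatic bromination, which in 5,7-di-O-benzylflavans goes to C8 because C6 lies between two benzyloxy groups and the catechol ring E is far less activated.

Step 5
Reactants: 5 Ar(L)–Br
Product: 7 Ar(L)–CHO (the C8 carbaldehyde), via aryllithium 6 (not isolated)
Conditions: n-BuLi, THF, −78 °C; DMF; H2O
Reagents that add atoms: N,N-dimethylformamide CN(C)C=O
Why: Bromine–lithium exchange followed by formylation of the aryllithium with DMF, the exchange at −78 °C being faster than any attack on the benzyl or silyl ethers.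

Step 6
Reactants: 7 Ar(L)–CHO
Product: 8 ethyl (E)-3-Ar(L)-prop-2-enoate
Conditions: Ph3P=CHCO2Et, toluene, 100 °C
Reagents that add atoms: ethyl (triphenylphosphoranylidene)acetate CCOC(=O)C=P(c1ccccc1)(c1ccccc1)c1ccccc1
Why: Wittig olefination with a stabilised ylide, which tolerates the di-ortho-substituted aldehyde on heating and gives the (E)-enoate.

Step 7
Reactants: 8 the (E)-enoate
Product: 10 (E)-3-Ar(L)-prop-2-en-1-ol, via enal 9 (not isolated)
Conditions: i-Bu2AlH, CH2Cl2, −78 °C; aq. potassium sodium tartrate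
Reagents that add atoms: none
Why: 1,2-Reduction of the unsaturated ester by an aluminium hydride through the enal, leaving the C=C bond and all ethers intact, with a neutral work-up so that the electron-rich cinnamyl alcohol does not ionise.

Step 8
Reactants: 10 the allylic alcohol, 11 3,5-bis(benzyloxy)phenol
Product: 12 aryl (E)-cinnamyl-type ether
Conditions: PPh3, DIAD, THF, 0 °C to rt
Reagents that add atoms: none
Why: Mitsunobu etherification of a primary allylic alcohol with a phenol under neutral conditions, substitution at the unhindered CH2 terminus keeping the (E)-alkene conjugated with ring D.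

Step 9
Reactants: 12 the aryl allyl ether
Product: 14 ortho-(1-arylallyl)phenol as both epimers at the new carbon, via ortho-dienone 13 (not isolated)
Conditions: PhNEt2, 190 °C, sealed tube, argon
Reagents that add atoms: none
Why: Aromatic Claisen rearrangement ([3,3] shift, then tautomerisation of the dienone) in which the two ortho positions of the phenol ring are equivalent and the amine solvent suppresses acid-promoted ionisation; the new stereocentre (upper C4) is not controlled, which is accepted because the two series are separated in step 13.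

Step 10
Reactants: 14 the phenol, 15 3,4-bis(benzyloxy)benzoic acid
Product: 16 aryl 3,4-bis(benzyloxy)benzoate
Conditions: DCC, DMAP, CH2Cl2, rt
Reagents that add atoms: none
Why: Steglich esterification, in which the acylpyridinium derived from the acid acylates the phenol under neutral conditions that leave the vinyl group and all ethers alone.

Step 11
Reactants: 16 the aryl benzoate
Product: 17 α-aryl vinyl ether (metathesis precursor)
Conditions: Cp2TiMe2, toluene, 70 °C, dark
Reagents that add atoms: dimethyltitanocene C[Ti](C)(C1C=CC=C1)C1C=CC=C1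
Why: Petasis methylenation, in which Cp2Ti=CH2 formed by loss of methane adds to the ester carbonyl and the oxatitanacyclobutane collapses to the enol ether; the reagent is not Lewis acidic, so the benzylic silyl ether and the acid-sensitive product survive.

Step 12
Reactants: 17 the α-aryl vinyl ether
Product: 18 the 2,4-diaryl-4H-chromene as both C4 epimers
Conditions: second-generation Grubbs catalyst RuCl2(=CHPh)(H2IMes)(PCy3) (15 mol %), 1,4-benzoquinone (cat.), toluene, 80 °C, argon sparge
Reagents that add atoms: none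
Why: The ruthenium benzylidene exchanges onto the monosubstituted vinyl group at C4, the resulting alkylidene adds (2+2) across the 1,1-disubstituted enol ether, and cycloreversion of the ruthenacyclobutane forms the C2=C3 bond while ethylene leaves with the argon stream. The closest known reaction type is ring-closing metathesis of enol ethers made by ester methylenation, which gives cyclic enol ethers including 4H-chromenes from 2-allylphenyl vinyl ethers. Ring C closes as a six-membered ring by alkene–alkene metathesis with the new double bond endocyclic, the tether being the ortho-disubstituted ring A. No stereocentre is created, since C4 is already present as both epimers and is untouched, and C2 and C3 become sp2. The step needs ring closure to win over intermolecular metathesis and over ruthenium hydride migration of the C4 vinyl group into conjugation; the ortho arrangement on ring A holds the two alkenes within reach, the bulk around both alkenes disfavours dimerisation, and benzoquinone suppresses isomerisation.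

Step 13
Reactants: 18 the 4H-chromene
Product: 20 the 2,3-trans-3,4-trans alcohol with upper unit (2S,3R,4R), via alkylborane 19 (not isolated)
Conditions: BH3·THF, THF, 0 °C to rt; NaOH aq., H2O2, 0 °C; chromatography on silica gel
Reagents that add atoms: hydrogen peroxide OO
Why: Hydroboration–oxidation of the enol ether puts boron on C3 and hydrogen on C2 in a syn addition to the face of C2=C3 opposite the pseudo-axial C4 aryl group, and oxidation with retention gives the 2,4-cis-diaryl alcohol with the 3-OH trans to both aryl groups; each C4 epimer of 18 reacts in this way, so 20, which comes from the (4R) epimer, is isolated by chromatography from the diastereomer that carries the mirror-image upper unit.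

Step 14
Reactants: 20 the 2,3-trans-3,4-trans alcohol
Product: 21 the 4-arylflavan-3-one with upper unit (2S,4R)
Conditions: Dess–Martin periodinane, pyridine, CH2Cl2, 0 °C
Reagents that add atoms: none
Why: Dess–Martin oxidation of the hindered secondary alcohol under buffered, non-enolising conditions, so the cis relationship of the C2 and C4 aryl groups is kept, the ketone being used at once.

Step 15
Reactants: 21 the ketone
Product: 22 the all-cis alcohol with upper unit (2S,3S,4R)
Conditions: LiBH(s-Bu)3, LiBr, THF, −78 °C; H2O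
Reagents that add atoms: none
Why: Reduction by a bulky trialkylborohydride, which delivers hydride to the carbonyl face opposite the two cis aryl groups, as in the reduction of flavan-3-ones to 2,3-cis alcohols, and so sets C3 (3S) cis to both aryl groups, the low temperature limiting enolisation toward C2 or C4.

Step 16
Reactants: 22 the bis-silyl all-cis alcohol
Product: 23 octa-O-benzyl triol
Conditions: Bu4NF, THF, 0 °C to rt
Reagents that add atoms: none
Why: Fluoride cleavage of both silyl ethers, driven by Si–F bond formation, which touches neither benzyl ethers nor stereocentres and leaves only aryl benzyl ethers for the last step.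

Step 17
Reactants: 23 the octa-O-benzyl triol
Product: 24 target, ent-epicatechin-(4β→8)-epicatechin-4β-ol
Conditions: H2 (1 atm), Pd(OH)2/C, THF/MeOH, rt
Reagents that add atoms: none
Why: Heterogeneous hydrogenolysis of the eight aryl benzyl ethers under neutral conditions, which should be much faster than cleavage of the free benzylic C4–OH of the lower unit or of the C4–aryl bond as long as no acid is present and hydrogen uptake is stopped at completion.

**Compound list**

1 | (−)-epicatechin, (2R,3R) | Oc1cc(O)c2c(c1)O[C@H](c1ccc(O)c(O)c1)[C@H](O)C2 | starting material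
2 | (2R,3R)-5,7-bis(benzyloxy)-2-[3,4-bis(benzyloxy)phenyl]chroman-3-ol | c1ccccc1COc1cc(OCc3ccccc3)c2c(c1)O[C@H](c1ccc(OCc3ccccc3)c(OCc3ccccc3)c1)[C@H](O)C2 | intermediate
3 | (2R,3R,4S)-5,7-bis(benzyloxy)-2-[3,4-bis(benzyloxy)phenyl]chromane-3,4-diol (2,3-cis, 3,4-trans) | c1ccccc1COc1cc(OCc3ccccc3)c2c(c1)O[C@H](c1ccc(OCc3ccccc3)c(OCc3ccccc3)c1)[C@H](O)[C@H]2O | intermediate
4 | 3,4-bis-O-TBS ether of 3, (2R,3S,4S), Ar(L)–H | c1ccccc1COc1cc(OCc3ccccc3)c2c(c1)O[C@H](c1ccc(OCc3ccccc3)c(OCc3ccccc3)c1)[C@H](O[Si](C)(C)C(C)(C)C)[C@H]2O[Si](C)(C)C(C)(C)C | intermediate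
5 | 8-bromo derivative of 4, Ar(L)–Br | c1ccccc1COc1cc(OCc3ccccc3)c2c(c1Br)O[C@H](c1ccc(OCc3ccccc3)c(OCc3ccccc3)c1)[C@H](O[Si](C)(C)C(C)(C)C)[C@H]2O[Si](C)(C)C(C)(C)C | intermediate
6 | 8-lithio derivative, Ar(L)–Li | c1ccccc1COc1cc(OCc3ccccc3)c2c(c1[Li])O[C@H](c1ccc(OCc3ccccc3)c(OCc3ccccc3)c1)[C@H](O[Si](C)(C)C(C)(C)C)[C@H]2O[Si](C)(C)C(C)(C)C | intermediate (not isolated)
7 | 8-carbaldehyde, Ar(L)–CHO | c1ccccc1COc1cc(OCc3ccccc3)c2c(c1C=O)O[C@H](c1ccc(OCc3ccccc3)c(OCc3ccccc3)c1)[C@H](O[Si](C)(C)C(C)(C)C)[C@H]2O[Si](C)(C)C(C)(C)C | intermediate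
8 | ethyl (E)-3-Ar(L)-prop-2-enoate | c1ccccc1COc1cc(OCc3ccccc3)c2c(c1/C=C/C(=O)OCC)O[C@H](c1ccc(OCc3ccccc3)c(OCc3ccccc3)c1)[C@H](O[Si](C)(C)C(C)(C)C)[C@H]2O[Si](C)(C)C(C)(C)C | intermediate
9 | (E)-3-Ar(L)-prop-2-enal | c1ccccc1COc1cc(OCc3ccccc3)c2c(c1/C=C/C=O)O[C@H](c1ccc(OCc3ccccc3)c(OCc3ccccc3)c1)[C@H](O[Si](C)(C)C(C)(C)C)[C@H]2O[Si](C)(C)C(C)(C)C | intermediate (not isolated)
10 | (E)-3-Ar(L)-prop-2-en-1-ol | c1ccccc1COc1cc(OCc3ccccc3)c2c(c1/C=C/CO)O[C@H](c1ccc(OCc3ccccc3)c(OCc3ccccc3)c1)[C@H](O[Si](C)(C)C(C)(C)C)[C@H]2O[Si](C)(C)C(C)(C)C | intermediate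
11 | 3,5-bis(benzyloxy)phenol | Oc1cc(OCc2ccccc2)cc(OCc2ccccc2)c1 | starting material
12 | 1,3-bis(benzyloxy)-5-{[(E)-3-Ar(L)-prop-2-enyl]oxy}benzene | c1ccccc1COc1cc(OCc3ccccc3)c2c(c1/C=C/COc1cc(OCc3ccccc3)cc(OCc3ccccc3)c1)O[C@H](c1ccc(OCc3ccccc3)c(OCc3ccccc3)c1)[C@H](O[Si](C)(C)C(C)(C)C)[C@H]2O[Si](C)(C)C(C)(C)C | intermediate
13 | 3,5-bis(benzyloxy)-6-[1-Ar(L)-prop-2-enyl]cyclohexa-2,4-dien-1-one, new centres undefined | c1ccccc1COc1cc(OCc3ccccc3)c2c(c1C(C=C)C1C(=O)C=C(OCc3ccccc3)C=C1OCc3ccccc3)O[C@H](c1ccc(OCc3ccccc3)c(OCc3ccccc3)c1)[C@H](O[Si](C)(C)C(C)(C)C)[C@H]2O[Si](C)(C)C(C)(C)C | intermediate (not isolated)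
14 | 3,5-bis(benzyloxy)-2-[1-Ar(L)-prop-2-enyl]phenol, both epimers at the allylic carbon (upper C4) | c1ccccc1COc1cc(OCc3ccccc3)c2c(c1C(C=C)c1c(O)cc(OCc3ccccc3)cc1OCc3ccccc3)O[C@H](c1ccc(OCc3ccccc3)c(OCc3ccccc3)c1)[C@H](O[Si](C)(C)C(C)(C)C)[C@H]2O[Si](C)(C)C(C)(C)C | intermediate
15 | 3,4-bis(benzyloxy)benzoic acid | OC(=O)c1ccc(OCc2ccccc2)c(OCc2ccccc2)c1 | starting material
16 | 3,5-bis(benzyloxy)-2-[1-Ar(L)-prop-2-enyl]phenyl 3,4-bis(benzyloxy)benzoate, both epimers | c1ccccc1COc1cc(OCc3ccccc3)c2c(c1C(C=C)c1c(OC(=O)c4ccc(OCc3ccccc3)c(OCc3ccccc3)c4)cc(OCc3ccccc3)cc1OCc3ccccc3)O[C@H](c1ccc(OCc3ccccc3)c(OCc3ccccc3)c1)[C@H](O[Si](C)(C)C(C)(C)C)[C@H]2O[Si](C)(C)C(C)(C)C | intermediate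
17 | 1,5-bis(benzyloxy)-3-{1-[3,4-bis(benzyloxy)phenyl]ethenyloxy}-2-[1-Ar(L)-prop-2-enyl]benzene, both epimers | c1ccccc1COc1cc(OCc3ccccc3)c2c(c1C(C=C)c1c(OC(=C)c4ccc(OCc3ccccc3)c(OCc3ccccc3)c4)cc(OCc3ccccc3)cc1OCc3ccccc3)O[C@H](c1ccc(OCc3ccccc3)c(OCc3ccccc3)c1)[C@H](O[Si](C)(C)C(C)(C)C)[C@H]2O[Si](C)(C)C(C)(C)C | intermediate
18 | 5,7-bis(benzyloxy)-2-[3,4-bis(benzyloxy)phenyl]-4-Ar(L)-4H-chromene, both C4 epimers | c1ccccc1COc1cc(OCc3ccccc3)c2c(c1)OC(c1ccc(OCc3ccccc3)c(OCc3ccccc3)c1)=CC2c1c(OCc3ccccc3)cc(OCc3ccccc3)c2c1O[C@H](c1ccc(OCc3ccccc3)c(OCc3ccccc3)c1)[C@H](O[Si](C)(C)C(C)(C)C)[C@H]2O[Si](C)(C)C(C)(C)C | intermediate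
19 | C3 alkylborane with the geometry of 20 (BH2 on C3 trans to both aryl groups), from the (4R) epimer of 18 | c1ccccc1COc1cc(OCc3ccccc3)c2c(c1)O[C@@H](c1ccc(OCc3ccccc3)c(OCc3ccccc3)c1)[C@H](B)[C@H]2c1c(OCc3ccccc3)cc(OCc3ccccc3)c2c1O[C@H](c1ccc(OCc3ccccc3)c(OCc3ccccc3)c1)[C@H](O[Si](C)(C)C(C)(C)C)[C@H]2O[Si](C)(C)C(C)(C)C | intermediate (not isolated)
20 | (2S,3R,4R)-5,7-bis(benzyloxy)-2-[3,4-bis(benzyloxy)phenyl]-4-Ar(L)-chroman-3-ol (2,3-trans, 3,4-trans) | c1ccccc1COc1cc(OCc3ccccc3)c2c(c1)O[C@@H](c1ccc(OCc3ccccc3)c(OCc3ccccc3)c1)[C@H](O)[C@H]2c1c(OCc3ccccc3)cc(OCc3ccccc3)c2c1O[C@H](c1ccc(OCc3ccccc3)c(OCc3ccccc3)c1)[C@H](O[Si](C)(C)C(C)(C)C)[C@H]2O[Si](C)(C)C(C)(C)C | intermediate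
21 | (2S,4R)-5,7-bis(benzyloxy)-2-[3,4-bis(benzyloxy)phenyl]-4-Ar(L)-chroman-3-one (2,4-cis) | c1ccccc1COc1cc(OCc3ccccc3)c2c(c1)O[C@@H](c1ccc(OCc3ccccc3)c(OCc3ccccc3)c1)C(=O)[C@H]2c1c(OCc3ccccc3)cc(OCc3ccccc3)c2c1O[C@H](c1ccc(OCc3ccccc3)c(OCc3ccccc3)c1)[C@H](O[Si](C)(C)C(C)(C)C)[C@H]2O[Si](C)(C)C(C)(C)C | intermediate
22 | (2S,3S,4R)-5,7-bis(benzyloxy)-2-[3,4-bis(benzyloxy)phenyl]-4-Ar(L)-chroman-3-ol (all-cis) | c1ccccc1COc1cc(OCc3ccccc3)c2c(c1)O[C@@H](c1ccc(OCc3ccccc3)c(OCc3ccccc3)c1)[C@@H](O)[C@H]2c1c(OCc3ccccc3)cc(OCc3ccccc3)c2c1O[C@H](c1ccc(OCc3ccccc3)c(OCc3ccccc3)c1)[C@H](O[Si](C)(C)C(C)(C)C)[C@H]2O[Si](C)(C)C(C)(C)C | intermediate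
23 | octa-O-benzyl ether of the target: upper (2S,3S,4R) all-cis 3-ol, lower (2R,3R,4S)-3,4-diol | c1ccccc1COc1cc(OCc3ccccc3)c2c(c1)O[C@@H](c1ccc(OCc3ccccc3)c(OCc3ccccc3)c1)[C@@H](O)[C@H]2c1c(OCc3ccccc3)cc(OCc3ccccc3)c2c1O[C@H](c1ccc(OCc3ccccc3)c(OCc3ccccc3)c1)[C@H](O)[C@H]2O | intermediate
24 | ent-epicatechin-(4β→8)-epicatechin-4β-ol: upper (2S,3S,4R), lower (2R,3R,4S) | Oc1cc(O)c2c(c1)O[C@@H](c1ccc(O)c(O)c1)[C@@H](O)[C@H]2c1c(O)cc(O)c2c1O[C@H](c1ccc(O)c(O)c1)[C@H](O)[C@H]2O | target

**Totals**
Total step count: 17. Longest linear sequence: 17 steps from (−)-epicatechin (11 and 15 enter as purchased materials).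

**Steps most likely to fail**

Step 9. At 190 °C the ether, whose allyl part carries the strongly donating ring D, may ionise to a phenoxide/allyl cation pair and recombine without positional control, giving C-allylation at the CH2 terminus, para attack or loss of the phenol. The fallback sets out from 5 and 11 and comes back at 14. Phenol 11 is ortho-formylated with MgCl2, Et3N and paraformaldehyde in MeCN to 2-hydroxy-4,6-bis(benzyloxy)benzaldehyde F1. Boc2O, i-Pr2NEt and DMAP convert F1 into the aryl tert-butyl carbonate F2. The aryllithium 6, made from 5 with n-BuLi at −78 °C, is added to the aldehyde of F2 to give the lithium alkoxide F3. Vinylmagnesium bromide CH2=CHMgBr is then added and the mixture warmed to 0 °C: the carbonate group moves to the benzylic oxygen and is expelled, the ortho-quinone methide F4 forms, and it takes up the vinyl Grignard reagent in a 1,4-addition to give 14 as both epimers. This is a known ortho-quinone methide generation and 1,4-addition sequence; it needs no heating and replaces steps 5 to 9.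

Step 12. The catalyst may fail to load on the crowded C4 vinyl group, ruthenium hydrides may move that double bond into conjugation before ring closure, or the catalyst may decay on the enol ether. The fallback sets out from 16 and comes back at 18. Ester 16 is treated with an excess of the Tebbe reagent Cp2Ti(μ-CH2)(μ-Cl)AlMe2 in THF containing pyridine. At rt this methylenates the ester to 17 in the flask; at 65 °C the titanocene alkylidene then carries out the metathesis with the vinyl group and closes ring C (olefinic ester cyclisation). No new compound is made.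

Step 17. Over-reduction may occur: hydrogenolysis of the benzylic C4–OH bond of the lower unit, helped by ionisation on an acidic catalyst surface, or acid-promoted self-condensation of the freed flavan-3,4-diol. The fallback sets out from 22 and comes back at 24. The benzyl ethers of 22 are hydrogenolysed first (H2, Pd(OH)2/C, EtOAc/THF) with both silyl ethers in place, giving the bis-silyl octaphenol F5, in which the bulky silyl ether keeps the lower C4–O bond from cleavage. The silyl groups are then removed with fluoride buffered by acetic acid (Bu4NF/AcOH, THF, 0 °C) to give 24.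

**Further compounds**

F1 | step 9 | 2-hydroxy-4,6-bis(benzyloxy)benzaldehyde | O=Cc1c(O)cc(OCc2ccccc2)cc1OCc1ccccc1
F2 | step 9 | 3,5-bis(benzyloxy)-2-formylphenyl tert-butyl carbonate | O=Cc1c(OC(=O)OC(C)(C)C)cc(OCc2ccccc2)cc1OCc1ccccc1
F3 | step 9 | lithium alkoxide from addition of 6 to the aldehyde of F2 (carbinol centre undefined) | [Li]OC(c1c(OC(=O)OC(C)(C)C)cc(OCc2ccccc2)cc1OCc1ccccc1)c1c(OCc3ccccc3)cc(OCc3ccccc3)c2c1O[C@H](c1ccc(OCc3ccccc3)c(OCc3ccccc3)c1)[C@H](O[Si](C)(C)C(C)(C)C)[C@H]2O[Si](C)(C)C(C)(C)C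
F4 | step 9 | ortho-quinone methide, 3,5-bis(benzyloxy)-6-[Ar(L)-methylidene]cyclohexa-2,4-dien-1-one | O=C1C=C(OCc2ccccc2)C=C(OCc2ccccc2)C1=Cc1c(OCc3ccccc3)cc(OCc3ccccc3)c2c1O[C@H](c1ccc(OCc3ccccc3)c(OCc3ccccc3)c1)[C@H](O[Si](C)(C)C(C)(C)C)[C@H]2O[Si](C)(C)C(C)(C)C
F0 | step 12 | none | none
F5 | step 17 | lower 3,4-bis-O-TBS ether of the target (all phenols free) | Oc1cc(O)c2c(c1)O[C@@H](c1ccc(O)c(O)c1)[C@@H](O)[C@H]2c1c(O)cc(O)c2c1O[C@H](c1ccc(O)c(O)c1)[C@H](O[Si](C)(C)C(C)(C)C)[C@H]2O[Si](C)(C)C(C)(C)C
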